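**Plan**

1. Retrosynthetic cuts: first the C10–C11 bond between the dienyl terminus and the carbinol carbon on the oxane (giving oxane aldehyde 12 and enyne lactone 30). In 30: the C2–C3 diene bond (Heck), the (Z)-C3=C4 olefin (iodo-Wittig), C8–C9 (Sonogashira), the C7 methyl/C8 (carboalumination) and C5–C6 (Evans alkylation). In 12: the oxane bonds O1–C6 and C5–C6 (Prins). In the lactone: the ring olefin (metathesis).
2. Forward order: the oxane ring is made first (Prins cyclisation, then C4 inversion), the dihydropyranone ring by ring-closing metathesis, the C5–C10 chain is grown linearly and joined to the lactone by a Heck reaction; the two halves are united last, followed by one desilylation.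
3. Stereochemistry: oxane C2 from (S)-glycidyl silyl ether; C5 and C6 from the Prins chair (2,6-cis, (Z)-olefin gives the axial methyl); C4 by Mitsunobu inversion; chain C5 by Evans alkylation; lactone C6 by Brown allylboration; C11 by chelate-controlled addition.
4. Enabling feature: the oxane ring oxygen O1 lies α to C11, so zinc can bridge O1 and the formyl oxygen of 12 in a five-membered chelate. The C9≡C10 terminal alkyne is the only unit of 30 that hydroborates fast, so the (E)-C9=C10 olefin, the C10–C11 bond and the C11 carbinol arise together from an alkyne and an aldehyde.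

Key step: step 20

Remark on the chemistry: chain locants C1–C11 run from the lactone to the carbinol, oxane atoms are O1, C2 (bearing C11) to C6. A silyl ether on O4 raises the CIP rank of C4 above C6, so oxane C5 is written R in the silyl ethers 11, 12 and 33 and S in the free alcohols, with no change in spatial arrangement.

**Part A – oxane aldehyde 12**

Step 1
Reactants: 1 (S)-tert-butyl(oxiran-2-ylmethoxy)diphenylsilane; 2 prop-1-yn-1-yllithium
Product: 3 (S)-1-[(tert-butyldiphenylsilyl)oxy]hex-4-yn-2-ol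
Conditions: BF3·OEt2, THF, −78 °C; then H2O
Reagents that add atoms: none
Why: BF3-promoted opening of a terminal epoxide by a lithium acetylide occurs at the CH2 terminus, so the stereocenter of 1 is carried over untouched.

Step 2
Reactants: 3 (S)-1-[(tert-butyldiphenylsilyl)oxy]hex-4-yn-2-ol
Product: 4 (S,Z)-1-[(tert-butyldiphenylsilyl)oxy]hex-4-en-2-ol
Conditions: H2 (1 atm), Pd/CaCO3 poisoned with Pb(OAc)2, quinoline, EtOAc, rt
Reagents that add atoms: none
Why: Lindlar semihydrogenation adds hydrogen syn on the poisoned surface and should stop at the (Z)-alkene; no stereocenter is touched.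

Step 3
Reactants: 4 (S,Z)-1-[(tert-butyldiphenylsilyl)oxy]hex-4-en-2-ol; 5 (E)-but-2-enal (crotonaldehyde)
Product: 7 (2S,3S,4S,6S)-6-{[(tert-butyldiphenylsilyl)oxy]methyl}-3-methyl-2-[(E)-prop-1-en-1-yl]oxan-4-ol, via trifluoroacetate ester 6 (not isolated)
Conditions: CF3CO2H, CH2Cl2, 0 °C→rt; evaporate; K2CO3, MeOH, rt
Reagents that add atoms: trifluoroacetic acid, OC(=O)C(F)(F)F (source of the C4 oxygen)
Why: Prins cyclisation: the oxocarbenium ion from 4 and 5 should close through a chair with the two ring-oxygen-flanking substituents equatorial (2,6-cis relative to the existing carbinol center), the (Z)-olefin places the methyl group axial and cis to propenyl, and trifluoroacetate traps the C4 cation equatorially; methanolysis frees the all-cis alcohol.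

Step 4
Reactants: 7 (2S,3S,4S,6S)-6-{[(tert-butyldiphenylsilyl)oxy]methyl}-3-methyl-2-[(E)-prop-1-en-1-yl]oxan-4-ol
Product: 8 (2S,3S,4R,6S)-6-{[(tert-butyldiphenylsilyl)oxy]methyl}-3-methyl-2-[(E)-prop-1-en-1-yl]oxan-4-yl 4-nitrobenzoate
Conditions: 4-O2NC6H4CO2H, PPh3, i-PrO2CN=NCO2i-Pr, toluene, 0 °C→rt
Reagents that add atoms: 4-nitrobenzoic acid, OC(=O)c1ccc(cc1)[N+](=O)[O-]
Why: Mitsunobu esterification displaces the equatorial oxyphosphonium group by SN2 along the open axial trajectory (the axial methyl lies on the other face, and an equatorial leaving group has no antiperiplanar ring hydrogen for elimination), inverting C4 to the axial ester.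

Step 5
Reactants: 8 (2S,3S,4R,6S)-6-{[(tert-butyldiphenylsilyl)oxy]methyl}-3-methyl-2-[(E)-prop-1-en-1-yl]oxan-4-yl 4-nitrobenzoate
Product: 9 (2S,3S,4R,6S)-6-{[(tert-butyldiphenylsilyl)oxy]methyl}-3-methyl-2-[(E)-prop-1-en-1-yl]oxan-4-ol
Conditions: K2CO3, MeOH, rt
Reagents that add atoms: none
Why: Base-catalysed transesterification cleaves the acyl–oxygen bond, so the inverted C4 configuration is kept and the silyl ether survives.

Step 6
Reactants: 9 (2S,3S,4R,6S)-6-{[(tert-butyldiphenylsilyl)oxy]methyl}-3-methyl-2-[(E)-prop-1-en-1-yl]oxan-4-ol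
Product: 10 (2S,3S,4R,6S)-6-(hydroxymethyl)-3-methyl-2-[(E)-prop-1-en-1-yl]oxan-4-ol
Conditions: Bu4NF, THF, 0 °C→rt
Reagents that add atoms: none
Why: Fluoride-induced cleavage of the silyl ether, driven by Si–F bond formation.

Step 7
Reactants: 10 (2S,3S,4R,6S)-6-(hydroxymethyl)-3-methyl-2-[(E)-prop-1-en-1-yl]oxan-4-ol
Product: 11 triethyl{[(2S,4R,5R,6S)-5-methyl-6-[(E)-prop-1-en-1-yl]-4-[(triethylsilyl)oxy]oxan-2-yl]methoxy}silane
Conditions: Et3SiCl (2.5 equiv), imidazole, DMF, 0 °C→rt
Reagents that add atoms: chlorotriethylsilane, CC[Si](Cl)(CC)CC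
Why: Standard silylation of both hydroxyl groups with a silyl chloride and imidazole.

Step 8
Reactants: 11 triethyl{[(2S,4R,5R,6S)-5-methyl-6-[(E)-prop-1-en-1-yl]-4-[(triethylsilyl)oxy]oxan-2-yl]methoxy}silane
Product: 12 (2S,4R,5R,6S)-5-methyl-6-[(E)-prop-1-en-1-yl]-4-[(triethylsilyl)oxy]oxane-2-carbaldehyde
Conditions: (COCl)2, DMSO, CH2Cl2, −78→−40 °C; Et3N, −78 °C→rt
Reagents that add atoms: none
Why: Swern oxidation applied directly to a bis-triethylsilyl ether: activated DMSO cleaves the unhindered primary Si–O bond and oxidises that position to the aldehyde, while the secondary axial silyl ether stays; the low temperature should keep the α-stereocenter intact.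

**Part B – vinyl lactone 17**

Step 9
Reactants: 13 prop-2-enal (acrolein)
Product: 15 (S)-hexa-1,5-dien-3-ol, via borinate ester 14 (not isolated)
Conditions: (−)-Ipc2BOMe [from (+)-α-pinene], C3H5MgBr, Et2O, 0 °C→rt; −78 °C, then 13; NaOH, H2O2, 0 °C→rt
Reagents that add atoms: allylmagnesium bromide, C=CC[Mg]Br
Why: Brown allylboration through a chair six-membered transition state under control of the isopinocampheyl groups; the reagent derived from (+)-α-pinene is known to give the (S)-carbinol from aldehydes whose substituent outranks allyl, and it adds 1,2 to the enal.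

Step 10
Reactants: 15 (S)-hexa-1,5-dien-3-ol
Product: 16 (S)-hexa-1,5-dien-3-yl prop-2-enoate
Conditions: CH2=CHCOCl, Et3N, DMAP (cat.), CH2Cl2, 0 °C
Reagents that add atoms: acryloyl chloride, C=CC(=O)Cl
Why: O-acylation of a secondary alcohol with an acid chloride; the stereocenter is not involved.

Step 11
Reactants: 16 (S)-hexa-1,5-dien-3-yl prop-2-enoate
Product: 17 (S)-6-vinyl-5,6-dihydro-2H-pyran-2-one
Conditions: RuCl2(=CHPh)(PCy3)2 (first-generation Grubbs catalyst, 5 mol %), CH2Cl2 (0.005 M), 40 °C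
Reagents that add atoms: none
Why: Ring-closing olefin metathesis of an acrylate: the carbene should load on the unhindered homoallylic terminus and close the six-membered lactone, since the allylic vinyl group is slower and could only give a strained butenolide.

**Part C – enyne lactone 30**

Step 12
Reactants: 18 (S)-4-benzyl-3-propionyloxazolidin-2-one; 19 3-bromoprop-1-yne (propargyl bromide)
Product: 21 (S)-4-benzyl-3-[(R)-2-methylpent-4-ynoyl]oxazolidin-2-one, via sodium Z-enolate 20 (not isolated)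
Conditions: NaN(SiMe3)2, THF, −78 °C; then 19, −78→−40 °C
Reagents that add atoms: none
Why: Evans alkylation: the chelated (Z)-enolate is alkylated on the face opposite the benzyl group, which sets the (R)-methyl stereocenter.

Step 13
Reactants: 21 (S)-4-benzyl-3-[(R)-2-methylpent-4-ynoyl]oxazolidin-2-one
Product: 22 (R)-2-methylpent-4-yn-1-ol
Conditions: LiBH4, Et2O, H2O (1 equiv), 0 °C; aq. NaOH
Reagents that add atoms: none
Why: Borohydride reduction of the activated imide carbonyl releases the auxiliary without touching the α-stereocenter or the alkyne.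

Step 14
Reactants: 22 (R)-2-methylpent-4-yn-1-ol
Product: 24 (R,E)-5-iodo-2,4-dimethylpent-4-en-1-ol, via alkenylalane 23 (not isolated)
Conditions: Al(CH3)3 (3 equiv), (C5H5)2ZrCl2 (25 mol %), CH2Cl2, 0 °C→rt; then I2, THF, −30→0 °C; H2O
Reagents that add atoms: trimethylaluminium, C[Al](C)C; iodine, II
Why: Negishi zirconium-catalysed carboalumination adds methyl and aluminium syn with methyl on the internal carbon, and iodinolysis proceeds with retention, giving the (E)-iodoalkene.

Step 15
Reactants: 24 (R,E)-5-iodo-2,4-dimethylpent-4-en-1-ol; 25 ethynyltrimethylsilane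
Product: 26 (R,E)-2,4-dimethyl-7-(trimethylsilyl)hept-4-en-6-yn-1-ol
Conditions: PdCl2(PPh3)2 (3 mol %), CuI (6 mol %), i-Pr2NH, THF, rt
Reagents that add atoms: none
Why: Sonogashira coupling of an alkenyl iodide with retention of olefin geometry; the free hydroxyl is tolerated.

Step 16
Reactants: 26 (R,E)-2,4-dimethyl-7-(trimethylsilyl)hept-4-en-6-yn-1-ol
Product: 27 (R,E)-2,4-dimethyl-7-(trimethylsilyl)hept-4-en-6-ynal
Conditions: TEMPO (10 mol %), PhI(OAc)2, CH2Cl2, rt
Reagents that add atoms: none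
Why: Nitroxyl-catalysed oxidation of a primary alcohol under non-basic conditions, so the α-methyl stereocenter should not epimerise; the aldehyde is used at once.

Step 17
Reactants: 27 (R,E)-2,4-dimethyl-7-(trimethylsilyl)hept-4-en-6-ynal
Product: 28 [(3E,6R,7Z)-8-iodo-4,6-dimethylnona-3,7-dien-1-yn-1-yl]trimethylsilane
Conditions: [Ph3PEt]I, n-BuLi, THF, rt; I2, −78 °C; NaN(SiMe3)2, −78→−20 °C; then 27, −78 °C
Reagents that add atoms: ethyltriphenylphosphonium iodide, CC[P+](c1ccccc1)(c1ccccc1)c1ccccc1.[I-]; iodine, II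
Why: Stork–Zhao-type Wittig olefination with the α-iodoethylidene ylide, a non-stabilised ylide that is expected to give the (Z)-iodoalkene under kinetic control.

Step 18
Reactants: 28 [(3E,6R,7Z)-8-iodo-4,6-dimethylnona-3,7-dien-1-yn-1-yl]trimethylsilane; 17 (S)-6-vinyl-5,6-dihydro-2H-pyran-2-one
Product: 29 (S)-6-[(1E,3Z,5R,7E)-3,5,7-trimethyl-10-(trimethylsilyl)deca-1,3,7-trien-9-yn-1-yl]-5,6-dihydro-2H-pyran-2-one
Conditions: Pd(OAc)2 (10 mol %), Bu4NCl, NaHCO3, DMF, rt→45 °C
Reagents that add atoms: none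
Why: Heck reaction under ligand-free phase-transfer conditions: oxidative addition with retention at the (Z)-iodide, syn-carbopalladation at the terminal vinyl carbon and syn-β-hydride elimination should give the (E)-olefin of the (1E,3Z)-diene; the lactone stereocenter is not involved.

Step 19
Reactants: 29 (S)-6-[(1E,3Z,5R,7E)-3,5,7-trimethyl-10-(trimethylsilyl)deca-1,3,7-trien-9-yn-1-yl]-5,6-dihydro-2H-pyran-2-one
Product: 30 (S)-6-[(1E,3Z,5R,7E)-3,5,7-trimethyldeca-1,3,7-trien-9-yn-1-yl]-5,6-dihydro-2H-pyran-2-one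
Conditions: Bu4NF, AcOH (1:1), THF, 0 °C→rt
Reagents that add atoms: none
Why: Fluoride attack at silicon cleaves the alkynyl C–Si bond; buffering with acetic acid is meant to protect the base-sensitive unsaturated lactone.

**Union and completion**

Step 20
Reactants: 30 (S)-6-[(1E,3Z,5R,7E)-3,5,7-trimethyldeca-1,3,7-trien-9-yn-1-yl]-5,6-dihydro-2H-pyran-2-one; 12 (2S,4R,5R,6S)-5-methyl-6-[(E)-prop-1-en-1-yl]-4-[(triethylsilyl)oxy]oxane-2-carbaldehyde
Product: 33 (S)-6-[(1E,3Z,5R,7E,9E,11S)-11-hydroxy-3,5,7-trimethyl-11-{(2S,4R,5R,6S)-5-methyl-6-[(E)-prop-1-en-1-yl]-4-[(triethylsilyl)oxy]oxan-2-yl}undeca-1,3,7,9-tetraen-1-yl]-5,6-dihydro-2H-pyran-2-one, via dienylborane 31 (not isolated), via dienylmethylzinc 32 (not isolated)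
Conditions: (c-C6H11)2BH, toluene, 0 °C→rt; Zn(CH3)2, −78 °C; then 12 and C2H5ZnCl (1.5 equiv), toluene/CH2Cl2, −78→−20 °C; aq. NH4Cl
Reagents that add atoms: none
Why: The terminal alkyne of 30 adds dicyclohexylborane syn with boron on the terminal carbon to give the (E,E)-dienylborane 31, boron-to-zinc exchange gives the dienyl(methyl)zinc 32, and 32 transfers only its dienyl group to the formyl carbon of 12, so the C10–C11 bond, the (E)-C9=C10 olefin and the C11 carbinol are formed in one operation from an alkyne and an aldehyde. The closest known reaction type is the one-pot hydroboration/boron-to-zinc transmetalation/alkenylzinc addition to aldehydes, in its chelation-controlled form with alkylzinc halide Lewis acids for α-oxygenated aldehydes, which is also known for dienylzinc reagents made from enynes. No ring is closed. The one new stereocenter (C11, S) is controlled by the oxane ring oxygen O1 α to the formyl carbon: zinc bridges O1 and the carbonyl oxygen in a five-membered chelate and the dienyl group enters from the face flanked by H2 and not by the ring CH2 (C3), which gives the 1,2-syn relation between O1 and the new hydroxyl required by the target (Felkin-type addition would give the epimer). The step needs chemoselectivity (alkyne over three other olefins and the unsaturated lactone; aldehyde over lactone) and chelate over Felkin control; the first rests on the large rate gap of a hindered dialkylborane between a terminal alkyne and tri- or 1,2-disubstituted or electron-poor olefins and on the inertness of organozincs toward esters, the second on the non-coordinating solvent and the Lewis-acidic ethylzinc chloride.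

Step 21
Reactants: 33 (S)-6-[(1E,3Z,5R,7E,9E,11S)-11-hydroxy-3,5,7-trimethyl-11-{(2S,4R,5R,6S)-5-methyl-6-[(E)-prop-1-en-1-yl]-4-[(triethylsilyl)oxy]oxan-2-yl}undeca-1,3,7,9-tetraen-1-yl]-5,6-dihydro-2H-pyran-2-one
Product: 34 (S)-6-[(1E,3Z,5R,7E,9E,11S)-11-hydroxy-11-{(2S,4R,5S,6S)-4-hydroxy-5-methyl-6-[(E)-prop-1-en-1-yl]oxan-2-yl}-3,5,7-trimethylundeca-1,3,7,9-tetraen-1-yl]-5,6-dihydro-2H-pyran-2-one (target)
Conditions: HF·pyridine, pyridine, THF, 0 °C
Reagents that add atoms: none
Why: Pyridine-buffered HF cleaves the secondary triethylsilyl ether under conditions that should be too mild to ionise the dienylic alcohol or open the lactone.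

**Compound list**

1 | (S)-tert-butyl(oxiran-2-ylmethoxy)diphenylsilane | CC(C)(C)[Si](OC[C@@H]1CO1)(c1ccccc1)c1ccccc1 | starting material
2 | prop-1-yn-1-yllithium | [Li]C#CC | starting material
3 | (S)-1-[(tert-butyldiphenylsilyl)oxy]hex-4-yn-2-ol | CC#CC[C@H](O)CO[Si](c1ccccc1)(c1ccccc1)C(C)(C)C | intermediate
4 | (S,Z)-1-[(tert-butyldiphenylsilyl)oxy]hex-4-en-2-ol | C/C=C\C[C@H](O)CO[Si](c1ccccc1)(c1ccccc1)C(C)(C)C | intermediate
5 | (E)-but-2-enal | C/C=C/C=O | starting material
6 | (2S,3S,4S,6S)-6-{[(tert-butyldiphenylsilyl)oxy]methyl}-3-methyl-2-[(E)-prop-1-en-1-yl]oxan-4-yl trifluoroacetate | C/C=C/[C@@H]1O[C@H](CO[Si](c2ccccc2)(c2ccccc2)C(C)(C)C)C[C@H](OC(=O)C(F)(F)F)[C@@H]1C | intermediate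
7 | (2S,3S,4S,6S)-6-{[(tert-butyldiphenylsilyl)oxy]methyl}-3-methyl-2-[(E)-prop-1-en-1-yl]oxan-4-ol | C/C=C/[C@@H]1O[C@H](CO[Si](c2ccccc2)(c2ccccc2)C(C)(C)C)C[C@H](O)[C@@H]1C | intermediate
8 | (2S,3S,4R,6S)-6-{[(tert-butyldiphenylsilyl)oxy]methyl}-3-methyl-2-[(E)-prop-1-en-1-yl]oxan-4-yl 4-nitrobenzoate | C/C=C/[C@@H]1O[C@H](CO[Si](c2ccccc2)(c2ccccc2)C(C)(C)C)C[C@@H](OC(=O)c2ccc(cc2)[N+](=O)[O-])[C@@H]1C | intermediate
9 | (2S,3S,4R,6S)-6-{[(tert-butyldiphenylsilyl)oxy]methyl}-3-methyl-2-[(E)-prop-1-en-1-yl]oxan-4-ol | C/C=C/[C@@H]1O[C@H](CO[Si](c2ccccc2)(c2ccccc2)C(C)(C)C)C[C@@H](O)[C@@H]1C | intermediate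
10 | (2S,3S,4R,6S)-6-(hydroxymethyl)-3-methyl-2-[(E)-prop-1-en-1-yl]oxan-4-ol | C/C=C/[C@@H]1O[C@H](CO)C[C@@H](O)[C@@H]1C | intermediate
11 | triethyl{[(2S,4R,5R,6S)-5-methyl-6-[(E)-prop-1-en-1-yl]-4-[(triethylsilyl)oxy]oxan-2-yl]methoxy}silane | C/C=C/[C@@H]1O[C@H](CO[Si](CC)(CC)CC)C[C@@H](O[Si](CC)(CC)CC)[C@@H]1C | intermediate
12 | (2S,4R,5R,6S)-5-methyl-6-[(E)-prop-1-en-1-yl]-4-[(triethylsilyl)oxy]oxane-2-carbaldehyde | C/C=C/[C@@H]1O[C@H](C=O)C[C@@H](O[Si](CC)(CC)CC)[C@@H]1C | intermediate
13 | prop-2-enal | C=CC=O | starting material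
14 | (S)-hexa-1,5-dien-3-yl diisopinocampheylborinate (isopinocampheyl groups of the (+)-α-pinene series) | C=C[C@H](CC=C)OB([C@@H]1C[C@@H]2C[C@H]([C@H]1C)C2(C)C)[C@@H]1C[C@@H]2C[C@H]([C@H]1C)C2(C)C | intermediate
15 | (S)-hexa-1,5-dien-3-ol | C=C[C@@H](O)CC=C | intermediate
16 | (S)-hexa-1,5-dien-3-yl prop-2-enoate | C=C[C@@H](OC(=O)C=C)CC=C | intermediate
17 | (S)-6-vinyl-5,6-dihydro-2H-pyran-2-one | C=C[C@@H]1CC=CC(=O)O1 | intermediate
18 | (S)-4-benzyl-3-propionyloxazolidin-2-one | CCC(=O)N1[C@@H](Cc2ccccc2)COC1=O | starting material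
19 | 3-bromoprop-1-yne | C#CCBr | starting material
20 | sodium (Z)-enolate of 18 | C/C=C(\[O-])N1[C@@H](Cc2ccccc2)COC1=O.[Na+] | intermediate
21 | (S)-4-benzyl-3-[(R)-2-methylpent-4-ynoyl]oxazolidin-2-one | C#CC[C@@H](C)C(=O)N1[C@@H](Cc2ccccc2)COC1=O | intermediate
22 | (R)-2-methylpent-4-yn-1-ol | C#CC[C@@H](C)CO | intermediate
23 | dimethylaluminium alkoxide of (R,E)-5-(dimethylalumanyl)-2,4-dimethylpent-4-en-1-ol | C[Al](C)/C=C(\C)C[C@@H](C)CO[Al](C)C | intermediate
24 | (R,E)-5-iodo-2,4-dimethylpent-4-en-1-ol | I/C=C(\C)C[C@@H](C)CO | intermediate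
25 | ethynyltrimethylsilane | C#C[Si](C)(C)C | starting material
26 | (R,E)-2,4-dimethyl-7-(trimethylsilyl)hept-4-en-6-yn-1-ol | C[Si](C)(C)C#C/C=C(\C)C[C@@H](C)CO | intermediate
27 | (R,E)-2,4-dimethyl-7-(trimethylsilyl)hept-4-en-6-ynal | C[Si](C)(C)C#C/C=C(\C)C[C@@H](C)C=O | intermediate
28 | [(3E,6R,7Z)-8-iodo-4,6-dimethylnona-3,7-dien-1-yn-1-yl]trimethylsilane | C[Si](C)(C)C#C/C=C(\C)C[C@@H](C)/C=C(C)\I | intermediate
29 | (S)-6-[(1E,3Z,5R,7E)-3,5,7-trimethyl-10-(trimethylsilyl)deca-1,3,7-trien-9-yn-1-yl]-5,6-dihydro-2H-pyran-2-one | C[Si](C)(C)C#C/C=C(\C)C[C@@H](C)/C=C(C)\C=C\[C@@H]1CC=CC(=O)O1 | intermediate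
30 | (S)-6-[(1E,3Z,5R,7E)-3,5,7-trimethyldeca-1,3,7-trien-9-yn-1-yl]-5,6-dihydro-2H-pyran-2-one | C#C/C=C(\C)C[C@@H](C)/C=C(C)\C=C\[C@@H]1CC=CC(=O)O1 | intermediate
31 | (E,E)-dienyl(dicyclohexyl)borane from 30 | C1CCCCC1B(C1CCCCC1)/C=C/C=C(\C)C[C@@H](C)/C=C(C)\C=C\[C@@H]1CC=CC(=O)O1 | intermediate
32 | (E,E)-dienyl(methyl)zinc from 31 | C[Zn]/C=C/C=C(\C)C[C@@H](C)/C=C(C)\C=C\[C@@H]1CC=CC(=O)O1 | intermediate
33 | O4-triethylsilyl ether of the target (full name in step 20) | C/C=C/[C@@H]1O[C@H]([C@@H](O)/C=C/C=C(\C)C[C@@H](C)/C=C(C)\C=C\[C@@H]2CC=CC(=O)O2)C[C@@H](O[Si](CC)(CC)CC)[C@@H]1C | intermediate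
34 | (S)-6-[(1E,3Z,5R,7E,9E,11S)-11-hydroxy-11-{(2S,4R,5S,6S)-4-hydroxy-5-methyl-6-[(E)-prop-1-en-1-yl]oxan-2-yl}-3,5,7-trimethylundeca-1,3,7,9-tetraen-1-yl]-5,6-dihydro-2H-pyran-2-one | C/C=C/[C@@H]1O[C@H]([C@@H](O)/C=C/C=C(\C)C[C@@H](C)/C=C(C)\C=C\[C@@H]2CC=CC(=O)O2)C[C@@H](O)[C@@H]1C | target

**Totals and risks**

Total step count: 21. Longest linear sequence: 10 steps (steps 12–19, then 20 and 21; the sequence 1–8, 20, 21 is equally long).

Steps most likely to fail:

1. Step 20. The addition may proceed with poor facial selectivity if Felkin-type attack competes with the O1/carbonyl zinc chelate, and the borane or zinc species may attack the unsaturated lactone. The fallback sets out from 30 and 12 and returns at 33. Hydrozirconation–iodination of 30 ((C5H5)2Zr(H)Cl, THF; then I2) would give the (E,E)-dienyl iodide F1. Nozaki–Hiyama–Kishi coupling of F1 with 12 (CrCl2, NiCl2 cat., DMSO/THF), which tolerates the lactone, would give 33 together with its (11R)-epimer F2. The unseparated mixture would be oxidised with MnO2 to the dienone F3. Reagent-controlled 1,2-reduction of F3 with (S)-2-methyl-CBS-oxazaborolidine and catecholborane at −78 °C, with the dienyl group expected to act as the large substituent so that hydride enters the Re face (the (R)-catalyst serves if the sense is reversed), would give 33.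

2. Step 3. The conjugated oxocarbenium ion is a weak electrophile, and competing oxonia-Cope scrambling, side-chain exchange with free aldehyde, or loss of the (Z)-olefin geometry may erode the C5/C6 stereochemistry. The fallback sets out from 4 and returns at 7 and generates the same cation without free aldehyde or water (segment-coupling Prins). Esterification of 4 with (E)-but-2-enoic acid (DCC, DMAP) would give the crotonate ester F4. Reduction with DIBAL-H at −78 °C and trapping with Ac2O/pyridine/DMAP would give the α-acetoxy ether F5. Ionisation with BF3·OEt2 and AcOH in hexane at 0 °C would give the all-cis 4-acetate F6, and K2CO3/MeOH would give 7.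

3. Step 18. The alkylpalladium intermediate may undergo β-acyloxy elimination, which opens the lactone, and the hindered (Z)-iodide may isomerise during slow insertion. The fallback sets out from 17 and 28 and returns at 29. Cross-metathesis of 17 with vinylboronic acid pinacol ester (second-generation Grubbs catalyst RuCl2(=CHPh)(PCy3)(H2IMes), CH2Cl2, 40 °C) would give the (E)-alkenylboronate F7. Suzuki–Miyaura coupling of F7 with 28 (PdCl2(dppf), aq. K3PO4, THF, rt), which fixes both olefin geometries in the coupling partners, would give 29.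

**Further compounds**

F1 | step 20 | (S)-6-[(1E,3Z,5R,7E,9E)-10-iodo-3,5,7-trimethyldeca-1,3,7,9-tetraen-1-yl]-5,6-dihydro-2H-pyran-2-one | I/C=C/C=C(\C)C[C@@H](C)/C=C(C)\C=C\[C@@H]1CC=CC(=O)O1
F2 | step 20 | (11R)-epimer of 33 | C/C=C/[C@@H]1O[C@H]([C@H](O)/C=C/C=C(\C)C[C@@H](C)/C=C(C)\C=C\[C@@H]2CC=CC(=O)O2)C[C@@H](O[Si](CC)(CC)CC)[C@@H]1C
F3 | step 20 | 11-oxo analogue (dienone) of 33 | C/C=C/[C@@H]1O[C@H](C(=O)/C=C/C=C(\C)C[C@@H](C)/C=C(C)\C=C\[C@@H]2CC=CC(=O)O2)C[C@@H](O[Si](CC)(CC)CC)[C@@H]1C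
F4 | step 3 | (S,Z)-1-[(tert-butyldiphenylsilyl)oxy]hex-4-en-2-yl (E)-but-2-enoate | C/C=C\C[C@H](OC(=O)/C=C/C)CO[Si](c1ccccc1)(c1ccccc1)C(C)(C)C
F5 | step 3 | (E)-1-{[(S,Z)-1-[(tert-butyldiphenylsilyl)oxy]hex-4-en-2-yl]oxy}but-2-en-1-yl acetate (epimers at the acetal carbon) | C/C=C\C[C@H](OC(OC(C)=O)/C=C/C)CO[Si](c1ccccc1)(c1ccccc1)C(C)(C)C
F6 | step 3 | (2S,3S,4S,6S)-6-{[(tert-butyldiphenylsilyl)oxy]methyl}-3-methyl-2-[(E)-prop-1-en-1-yl]oxan-4-yl acetate | C/C=C/[C@@H]1O[C@H](CO[Si](c2ccccc2)(c2ccccc2)C(C)(C)C)C[C@H](OC(C)=O)[C@@H]1C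
F7 | step 18 | (S,E)-6-[2-(4,4,5,5-tetramethyl-1,3,2-dioxaborolan-2-yl)vinyl]-5,6-dihydro-2H-pyran-2-one | CC1(C)OB(/C=C/[C@@H]2CC=CC(=O)O2)OC1(C)C
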